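**Retrosynthetic overview**

1. Numbering: C1 ester carbon, C2 (CHMe), C3 and C6 the ring carbons joined through O–O, chain C7–C18. The last bond made is C12–C13, by 9-BBN hydroboration of a C9=C10(Me)–C11=C12 terminal diene on the finished dioxane and Suzuki–Miyaura B-alkyl coupling with (E)-1-iodo-2,6-dimethylhepta-1,5-diene (C13–C18).
2. Enabling feature: C12 is a CH2 homoallylic to the C9=C10 olefin, i.e. the terminus of a 2-methylbuta-1,3-diene that 9-BBN unmasks as a primary borane. The only O–O bond lies in a six-membered dialkyl peroxide between quaternary C6 and secondary C3, with no O–H, which 9-BBN and palladium should leave intact at room temperature.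
3. The diene is made the same way one isoprene unit earlier: C8–C9 from a 6-vinyl-1,2-dioxane (C7=C8) and (E)-1-iodo-2-methylbuta-1,3-diene. The vinyl group comes from a C7,C8-diol by glycol cleavage and methylenation.
4. The 1,2-dioxane is the only ring and is closed once, early: C3–O by 6-exo SN2 of a C6 tertiary hydroperoxide on a C3 mesylate (inversion). C6–OOH comes from perhydrolysis of a Sharpless epoxide (inversion), C2/C3 from a Brown anti-crotylboration, C1 from cleavage of the crotyl vinyl group.
5. C3–C7 and the C6 methyl come from geranyl acetate; both E-iodoalkenes come from zirconium-catalysed carboalumination of terminal alkynes.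

Key step: step 18

Remark: (E)-crotyl-B(Ipc)2 made from (−)-Ipc2BOMe is taken to attack the aldehyde face that gives the (6R) alcohol, as with simple unbranched aldehydes; the dioxane O–O bond and the β-peroxy ester are taken to tolerate 9-BBN, mild aqueous base and palladium at room temperature, but not strong base.

**Step 1**
Reactants: 1 geranyl acetate [(2E)-3,7-dimethylocta-2,6-dien-1-yl acetate]
Product: 2 (2E)-3-methyl-6-oxohex-2-en-1-yl acetate
Conditions: O3 (1 equiv), CH2Cl2/pyridine, −78 °C; Me2S, −78 °C → rt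
Reagents that add atoms: ozone, [O-][O+]=O
Why: Criegee ozonolysis with one equivalent of ozone should cleave only the electron-rich terminal trisubstituted alkene, because the other alkene is deactivated by the allylic acetoxy group; no stereocentre is formed.

**Step 2**
Reactants: 2 (2E)-3-methyl-6-oxohex-2-en-1-yl acetate
Product: 3 (2E,6R,7S)-6-hydroxy-3,7-dimethylnona-2,8-dien-1-yl acetate
Conditions: (E)-crotyl-B(Ipc)2 (separately prepared from (−)-Ipc2BOMe), THF, −78 °C; then ethanolamine, Et2O, rt
Reagents that add atoms: (E)-crotyldiisopinocampheylborane, C/C=C/CB([C@@H]1C[C@@H]2C[C@H]([C@H]1C)C2(C)C)[C@@H]1C[C@@H]2C[C@H]([C@H]1C)C2(C)C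
Why: Brown crotylboration through a closed chair (Zimmerman–Traxler) transition state, in which the E-crotyl geometry should give the anti relationship and the (+)-α-pinene-derived isopinocampheyl groups the (6R,7S) absolute configuration, which fixes C2 and (after one later inversion) C3 of the target.

**Step 3**
Reactants: 3 (2E,6R,7S)-6-hydroxy-3,7-dimethylnona-2,8-dien-1-yl acetate
Product: 4 (2E,6R,7S)-6-(methanesulfonyloxy)-3,7-dimethylnona-2,8-dien-1-yl acetate
Conditions: MsCl, Et3N, CH2Cl2, 0 °C
Reagents that add atoms: methanesulfonyl chloride, CS(=O)(=O)Cl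
Why: O-sulfonylation of the secondary alcohol leaves both stereocentres untouched and turns the C–O bond into the leaving group for the later SN2 ring closure.

**Step 4**
Reactants: 4 (2E,6R,7S)-6-(methanesulfonyloxy)-3,7-dimethylnona-2,8-dien-1-yl acetate
Product: 5 (3S,4R,7E)-9-hydroxy-3,7-dimethylnona-1,7-dien-4-yl methanesulfonate
Conditions: K2CO3 (0.2 equiv), MeOH, 0 °C
Reagents that add atoms: none
Why: Base-catalysed transesterification with methanol should remove only the primary allylic acetate, since the secondary mesylate is not attacked by carbonate in cold methanol.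

**Step 5**
Reactants: 5 (3S,4R,7E)-9-hydroxy-3,7-dimethylnona-1,7-dien-4-yl methanesulfonate
Product: 6 (3S,4R)-6-[(2R,3R)-3-(hydroxymethyl)-2-methyloxiran-2-yl]-3-methylhex-1-en-4-yl methanesulfonate
Conditions: Ti(OiPr)4 (cat.), D-(−)-diethyl tartrate (cat.), t-BuOOH, 4 Å MS, CH2Cl2, −20 °C
Reagents that add atoms: tert-butyl hydroperoxide, CC(C)(C)OO
Why: Sharpless asymmetric epoxidation of the E-trisubstituted allylic alcohol, where D-(−)-diethyl tartrate should deliver oxygen under reagent control to give the (2R,3R)-epoxide, and the terminal vinyl group (no allylic OH) is not epoxidised.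

**Step 6**
Reactants: 6 (3S,4R)-6-[(2R,3R)-3-(hydroxymethyl)-2-methyloxiran-2-yl]-3-methylhex-1-en-4-yl methanesulfonate
Product: 7 (3S,4R,7S,8R)-7-hydroperoxy-8,9-dihydroxy-3,7-dimethylnon-1-en-4-yl methanesulfonate
Conditions: H2O2 (anhydrous, in Et2O, excess), H3PMo12O40 (cat.), rt
Reagents that add atoms: hydrogen peroxide, OO
Why: Molybdenum-acid-catalysed perhydrolysis of the epoxide, in which H2O2 should attack the tertiary epoxide carbon from the backside (borderline SN2, inversion) and so set the peroxide-bearing quaternary carbon (later C6), while the secondary carbinol keeps its configuration.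

**Step 7**
Reactants: 7 (3S,4R,7S,8R)-7-hydroperoxy-8,9-dihydroxy-3,7-dimethylnon-1-en-4-yl methanesulfonate
Product: 8 (1R)-1-[(3S,6S)-6-[(2S)-but-3-en-2-yl]-3-methyl-1,2-dioxan-3-yl]ethane-1,2-diol
Conditions: CsOH·H2O (1.1 equiv), DMF, 0 °C → rt
Reagents that add atoms: none
Why: Intramolecular Williamson-type 6-exo-tet O-alkylation, in which the hydroperoxide (pKa about 12.5) is deprotonated selectively over the diol and should displace the secondary mesylate with inversion, closing the 1,2-dioxane and setting the ring CH stereocentre (later C3).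

**Step 8**
Reactants: 8 (1R)-1-[(3S,6S)-6-[(2S)-but-3-en-2-yl]-3-methyl-1,2-dioxan-3-yl]ethane-1,2-diol
Product: 10 (2R)-2-[(3S,6S)-6-[(1R)-1,2-dihydroxyethyl]-6-methyl-1,2-dioxan-3-yl]propanoic acid, via aldehyde 9 (not isolated)
Conditions: O3, MeCN/H2O 9:1, 0 °C; then NaClO2, NaH2PO4, 0 °C → rt
Reagents that add atoms: ozone, [O-][O+]=O; sodium chlorite, [Na+].[O-]Cl=O
Why: Ozonolysis in aqueous acetonitrile (water traps the carbonyl oxide, so the aldehyde forms directly) followed in the same flask by Pinnick oxidation, a buffered non-basic sequence that should avoid both epimerisation of the α-methyl centre and β-elimination of the peroxide.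

**Step 9**
Reactants: 10 (2R)-2-[(3S,6S)-6-[(1R)-1,2-dihydroxyethyl]-6-methyl-1,2-dioxan-3-yl]propanoic acid
Product: 11 methyl (2R)-2-[(3S,6S)-6-[(1R)-1,2-dihydroxyethyl]-6-methyl-1,2-dioxan-3-yl]propanoate
Conditions: Me3SiCHN2, toluene/MeOH 4:1, 0 °C
Reagents that add atoms: (trimethylsilyl)diazomethane, C[Si](C)(C)C=[N+]=[N-]
Why: O-methylation of the carboxylic acid by (trimethylsilyl)diazomethane in methanol is a neutral esterification that touches neither the diol nor the peroxide.

**Step 10**
Reactants: 11 methyl (2R)-2-[(3S,6S)-6-[(1R)-1,2-dihydroxyethyl]-6-methyl-1,2-dioxan-3-yl]propanoate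
Product: 12 methyl (2R)-2-[(3S,6S)-6-formyl-6-methyl-1,2-dioxan-3-yl]propanoate
Conditions: NaIO4, THF/pH 7 buffer, 0 °C
Reagents that add atoms: none
Why: Malaprade glycol cleavage through a cyclic periodate ester should give the aldehyde on the quaternary ring carbon (no α-hydrogen, so no epimerisation) and removes the now superfluous carbinol stereocentre.

**Step 11**
Reactants: 12 methyl (2R)-2-[(3S,6S)-6-formyl-6-methyl-1,2-dioxan-3-yl]propanoate
Product: 13 methyl (2R)-2-[(3S,6S)-6-ethenyl-6-methyl-1,2-dioxan-3-yl]propanoate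
Conditions: Ph3PCH3Br, KN(SiMe3)2 (ylide preformed, no excess base), THF, −78 → 0 °C
Reagents that add atoms: methyltriphenylphosphonium bromide, C[P+](c1ccccc1)(c1ccccc1)c1ccccc1.[Br-]
Why: Wittig methylenation, in which addition of the ylide to the electron-poor α-peroxy aldehyde at −78 °C should be faster than deprotonation next to the ester.

**Step 12**
Reactants: 14 prop-2-yn-1-ol
Product: 16 (2E)-3-iodo-2-methylprop-2-en-1-ol, via alkenylalane 15 (not isolated)
Conditions: Me3Al (3 equiv), Cp2ZrCl2 (cat.), CH2Cl2, 0 °C → rt; then I2, THF, −30 → 0 °C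
Reagents that add atoms: trimethylaluminium, C[Al](C)C; iodine, II
Why: Negishi zirconium-catalysed carboalumination adds Me–Al syn across the alkyne with aluminium on the terminal carbon, and iodinolysis with retention should give the E-iodoalkene.

**Step 13**
Reactants: 16 (2E)-3-iodo-2-methylprop-2-en-1-ol
Product: 17 (2E)-3-iodo-2-methylprop-2-enal
Conditions: MnO2, CH2Cl2, rt
Reagents that add atoms: none
Why: Allylic alcohol oxidation with MnO2 stops at the aldehyde and should not isomerise the iodoalkene.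

**Step 14**
Reactants: 17 (2E)-3-iodo-2-methylprop-2-enal
Product: 18 (1E)-1-iodo-2-methylbuta-1,3-diene
Conditions: Ph3PCH3Br, KN(SiMe3)2, Et2O, −78 → 0 °C; kept as a cold solution
Reagents that add atoms: methyltriphenylphosphonium bromide, C[P+](c1ccccc1)(c1ccccc1)c1ccccc1.[Br-]
Why: Wittig methylenation of the enal builds the terminal diene and leaves the E-iodoalkene geometry untouched.

**Step 15**
Reactants: 13 methyl (2R)-2-[(3S,6S)-6-ethenyl-6-methyl-1,2-dioxan-3-yl]propanoate; 18 (1E)-1-iodo-2-methylbuta-1,3-diene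
Product: 20 methyl (2R)-2-[(3S,6R)-6-methyl-6-[(3E)-4-methylhexa-3,5-dien-1-yl]-1,2-dioxan-3-yl]propanoate, via B-alkyl-9-BBN adduct 19 (not isolated)
Conditions: 9-BBN-H, THF, 0 °C → rt; then H2O, 18, Pd(dppf)Cl2 (cat.), AsPh3, Cs2CO3, DMF, rt
Reagents that add atoms: none
Why: Anti-Markovnikov hydroboration of the monosubstituted vinyl group and Suzuki–Miyaura B-alkyl coupling with retention of the iodoalkene geometry form C8–C9, and the vinyl group is fully consumed before palladium is added, so that no allylic peroxide meets zerovalent palladium.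

**Step 16**
Reactants: 21 5-bromo-2-methylpent-2-ene
Product: 22 6-methylhept-5-en-1-yne
Conditions: LiC≡CH·H2NCH2CH2NH2, DMSO, 10 °C → rt
Reagents that add atoms: lithium acetylide–ethylenediamine complex, [Li+].[C-]#C.NCCN
Why: SN2 alkylation of lithium acetylide by the primary homoallylic bromide in a dipolar aprotic solvent.

**Step 17**
Reactants: 22 6-methylhept-5-en-1-yne
Product: 24 (1E)-1-iodo-2,6-dimethylhepta-1,5-diene, via alkenylalane 23 (not isolated)
Conditions: Me3Al (2 equiv), Cp2ZrCl2 (cat.), CH2Cl2, 0 °C → rt; then I2, THF, −30 → 0 °C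
Reagents that add atoms: trimethylaluminium, C[Al](C)C; iodine, II
Why: Negishi zirconium-catalysed syn-carboalumination of the terminal alkyne (the trisubstituted alkene is inert) and iodinolysis with retention should give the E-iodoalkene.

**Step 18**
Reactants: 20 methyl (2R)-2-[(3S,6R)-6-methyl-6-[(3E)-4-methylhexa-3,5-dien-1-yl]-1,2-dioxan-3-yl]propanoate; 24 (1E)-1-iodo-2,6-dimethylhepta-1,5-diene
Product: 26 methyl (2R)-2-[(3S,6R)-6-methyl-6-[(3E,7E)-4,8,12-trimethyltrideca-3,7,11-trien-1-yl]-1,2-dioxan-3-yl]propanoate, via B-alkyl-9-BBN adduct 25 (not isolated)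
Conditions: 9-BBN-H, THF, 0 °C → rt; then H2O, 24, Pd(dppf)Cl2 (cat.), AsPh3, Cs2CO3, DMF, rt
Reagents that add atoms: none
Why: 9-BBN-H should add syn and anti-Markovnikov only to the monosubstituted C11=C12 end of the 2-methyl-1,3-diene (the trisubstituted C9=C10 alkene, the ester and the dialkyl peroxide are not attacked at room temperature), giving the primary C12 borane; base turns it into a borate, zerovalent palladium inserts into the C–I bond of the E-iodoalkene with retention, and B-to-Pd transfer followed by reductive elimination forms C12–C13. The closest known reaction type is the Suzuki–Miyaura B-alkyl coupling of homoallylic 9-BBN adducts with E-iodoalkenes used to assemble head-to-tail 1,5-dienes of polyprenyl chains. No ring is closed and no stereocentre is created; the three dioxane stereocentres are spectators. The C13=C14 geometry is carried over from the iodoalkene (fixed by syn-carboalumination) and the C9=C10 geometry from the diene, so both E-olefins of the skipped triene are set before the coupling. The step needs C–I insertion and C–B transfer to win over O–O cleavage, β-hydride elimination and ester hydrolysis: the O–O bond is a hindered dialkyl peroxide on quaternary C6 without O–H, dppf with AsPh3 speeds up transmetalation and reductive elimination, and the medium is only mildly basic at room temperature. In this one operation the last nine skeletal carbons are attached and the target should be reached without any protecting group.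

**Compound list**

1 | geranyl acetate, (2E)-3,7-dimethylocta-2,6-dien-1-yl acetate | CC(=O)OC/C=C(\C)CCC=C(C)C | starting material
2 | (2E)-3-methyl-6-oxohex-2-en-1-yl acetate | CC(=O)OC/C=C(\C)CCC=O | intermediate
3 | (2E,6R,7S)-6-hydroxy-3,7-dimethylnona-2,8-dien-1-yl acetate | C=C[C@H](C)[C@H](O)CC/C(C)=C/COC(C)=O | intermediate
4 | (2E,6R,7S)-6-(methanesulfonyloxy)-3,7-dimethylnona-2,8-dien-1-yl acetate | C=C[C@H](C)[C@H](OS(C)(=O)=O)CC/C(C)=C/COC(C)=O | intermediate
5 | (3S,4R,7E)-9-hydroxy-3,7-dimethylnona-1,7-dien-4-yl methanesulfonate | C=C[C@H](C)[C@H](OS(C)(=O)=O)CC/C(C)=C/CO | intermediate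
6 | (3S,4R)-6-[(2R,3R)-3-(hydroxymethyl)-2-methyloxiran-2-yl]-3-methylhex-1-en-4-yl methanesulfonate | C=C[C@H](C)[C@H](OS(C)(=O)=O)CC[C@](C)([C@H]1CO)O1 | intermediate
7 | (3S,4R,7S,8R)-7-hydroperoxy-8,9-dihydroxy-3,7-dimethylnon-1-en-4-yl methanesulfonate | C=C[C@H](C)[C@H](OS(C)(=O)=O)CC[C@@](C)([C@H](O)CO)OO | intermediate
8 | (1R)-1-[(3S,6S)-6-[(2S)-but-3-en-2-yl]-3-methyl-1,2-dioxan-3-yl]ethane-1,2-diol | C=C[C@H](C)[C@@H]1CC[C@@](C)([C@H](O)CO)OO1 | intermediate
9 | (2R)-2-[(3S,6S)-6-[(1R)-1,2-dihydroxyethyl]-6-methyl-1,2-dioxan-3-yl]propanal | O=C[C@H](C)[C@@H]1CC[C@@](C)([C@H](O)CO)OO1 | intermediate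
10 | (2R)-2-[(3S,6S)-6-[(1R)-1,2-dihydroxyethyl]-6-methyl-1,2-dioxan-3-yl]propanoic acid | OC(=O)[C@H](C)[C@@H]1CC[C@@](C)([C@H](O)CO)OO1 | intermediate
11 | methyl (2R)-2-[(3S,6S)-6-[(1R)-1,2-dihydroxyethyl]-6-methyl-1,2-dioxan-3-yl]propanoate | COC(=O)[C@H](C)[C@@H]1CC[C@@](C)([C@H](O)CO)OO1 | intermediate
12 | methyl (2R)-2-[(3S,6S)-6-formyl-6-methyl-1,2-dioxan-3-yl]propanoate | COC(=O)[C@H](C)[C@@H]1CC[C@@](C)(C=O)OO1 | intermediate
13 | methyl (2R)-2-[(3S,6S)-6-ethenyl-6-methyl-1,2-dioxan-3-yl]propanoate | COC(=O)[C@H](C)[C@@H]1CC[C@@](C)(C=C)OO1 | intermediate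
14 | prop-2-yn-1-ol | C#CCO | starting material
15 | [(1E)-3-(dimethylalumanyloxy)-2-methylprop-1-en-1-yl]dimethylalumane | C[Al](C)/C=C(\C)CO[Al](C)C | intermediate
16 | (2E)-3-iodo-2-methylprop-2-en-1-ol | I/C=C(\C)CO | intermediate
17 | (2E)-3-iodo-2-methylprop-2-enal | I/C=C(\C)C=O | intermediate
18 | (1E)-1-iodo-2-methylbuta-1,3-diene | I/C=C(\C)C=C | intermediate
19 | methyl (2R)-2-[(3S,6R)-6-[2-(9-borabicyclo[3.3.1]nonan-9-yl)ethyl]-6-methyl-1,2-dioxan-3-yl]propanoate | COC(=O)[C@H](C)[C@@H]1CC[C@@](C)(CCB2C3CCCC2CCC3)OO1 | intermediate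
20 | methyl (2R)-2-[(3S,6R)-6-methyl-6-[(3E)-4-methylhexa-3,5-dien-1-yl]-1,2-dioxan-3-yl]propanoate | COC(=O)[C@H](C)[C@@H]1CC[C@@](C)(CC/C=C(\C)C=C)OO1 | intermediate
21 | 5-bromo-2-methylpent-2-ene | CC(C)=CCCBr | starting material
22 | 6-methylhept-5-en-1-yne | C#CCCC=C(C)C | intermediate
23 | [(1E)-2,6-dimethylhepta-1,5-dien-1-yl]dimethylalumane | C[Al](C)/C=C(\C)CCC=C(C)C | intermediate
24 | (1E)-1-iodo-2,6-dimethylhepta-1,5-diene | I/C=C(\C)CCC=C(C)C | intermediate
25 | methyl (2R)-2-[(3S,6R)-6-[(3E)-6-(9-borabicyclo[3.3.1]nonan-9-yl)-4-methylhex-3-en-1-yl]-6-methyl-1,2-dioxan-3-yl]propanoate | COC(=O)[C@H](C)[C@@H]1CC[C@@](C)(CC/C=C(\C)CCB2C3CCCC2CCC3)OO1 | intermediate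
26 | methyl (2R)-2-[(3S,6R)-6-methyl-6-[(3E,7E)-4,8,12-trimethyltrideca-3,7,11-trien-1-yl]-1,2-dioxan-3-yl]propanoate | COC(=O)[C@H](C)[C@@H]1CC[C@@](C)(CC/C=C(\C)CC/C=C(\C)CCC=C(C)C)OO1 | target

**Step count**

Total step count: 18. Longest linear sequence: 13 steps (steps 1–11, 15, 18).

**Steps most likely to fail**

Step 7. Instead of O-alkylation by the peroxide anion, the base may cause E2 loss of the mesylate toward the allylic C–H, alkylation on a diol oxygen, or fragmentation of the β-hydroxy hydroperoxide. The fallback reverses the roles of the two ring carbons; it sets out from 5 and comes back at 8. Compound 5 is treated with 2-methoxyprop-2-yl hydroperoxide and CsOH in DMF, which should displace the mesylate with inversion and give the peroxyketal (2E,6S,7S)-6-[(2-methoxypropan-2-yl)peroxy]-3,7-dimethylnona-2,8-dien-1-ol F1. Sharpless epoxidation under the conditions of step 5 should then give the epoxy peroxyketal [(2R,3R)-3-[(3S,4S)-3-[(2-methoxypropan-2-yl)peroxy]-4-methylhex-5-en-1-yl]-3-methyloxiran-2-yl]methanol F2. Aqueous acetic acid in THF removes the ketal to give the epoxy hydroperoxide [(2R,3R)-3-[(3S,4S)-3-hydroperoxy-4-methylhex-5-en-1-yl]-3-methyloxiran-2-yl]methanol F3. Catalytic camphorsulfonic acid in CH2Cl2 should then close the dioxane by 6-exo opening of the epoxide at its tertiary carbon with inversion, which gives 8.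

Step 18. The palladium stage may stall (slow boron-to-palladium transfer), so that protodeboronation, reduction of the iodoalkene or attack of zerovalent palladium on the O–O bond takes over. The fallback reverses the polarity of the two partners; it sets out from 20 and 24 and comes back at 26. Diene 20 is hydroborated as before and the borane 25 is oxidised with NaBO3·4H2O to the primary alcohol methyl (2R)-2-[(3S,6R)-6-[(3E)-6-hydroxy-4-methylhex-3-en-1-yl]-6-methyl-1,2-dioxan-3-yl]propanoate F5. An Appel reaction (I2, PPh3, imidazole, CH2Cl2, 0 °C) gives the primary iodide methyl (2R)-2-[(3S,6R)-6-[(3E)-6-iodo-4-methylhex-3-en-1-yl]-6-methyl-1,2-dioxan-3-yl]propanoate F6. Iodide 24 is converted with t-BuLi (−78 °C) and ZnBr2 into the alkenylzinc reagent bromo[(1E)-2,6-dimethylhepta-1,5-dien-1-yl]zinc F7. A Negishi coupling of F6 with F7 (Pd2(dba)3, P(c-C5H9)3, N-methylimidazole, THF/NMP) should form the same C12–C13 bond and give 26.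

Step 11. The basic ylide may deprotonate next to the ester and open the dioxane by β-elimination of the peroxide, or attack the O–O bond. The fallback avoids both the aldehyde and the ylide by a Corey–Winter olefination of the diol; it sets out from 11 and comes back at 13. Diol 11 and 1,1'-thiocarbonyldiimidazole (toluene, rt) give the cyclic thionocarbonate methyl (2R)-2-[(3S,6S)-6-methyl-6-[(4R)-2-sulfanylidene-1,3-dioxolan-4-yl]-1,2-dioxan-3-yl]propanoate F4. Treatment with 1,3-dimethyl-2-phenyl-1,3,2-diazaphospholidine (THF, 40 °C) should give 13 directly, with C8 retained from the diol.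

Further compounds
F1 | step 7 | (2E,6S,7S)-6-[(2-methoxypropan-2-yl)peroxy]-3,7-dimethylnona-2,8-dien-1-ol | C=C[C@H](C)[C@@H](OOC(C)(C)OC)CC/C(C)=C/CO
F2 | step 7 | [(2R,3R)-3-[(3S,4S)-3-[(2-methoxypropan-2-yl)peroxy]-4-methylhex-5-en-1-yl]-3-methyloxiran-2-yl]methanol | C=C[C@H](C)[C@@H](OOC(C)(C)OC)CC[C@](C)([C@H]1CO)O1
F3 | step 7 | [(2R,3R)-3-[(3S,4S)-3-hydroperoxy-4-methylhex-5-en-1-yl]-3-methyloxiran-2-yl]methanol | C=C[C@H](C)[C@@H](OO)CC[C@](C)([C@H]1CO)O1
F4 | step 11 | methyl (2R)-2-[(3S,6S)-6-methyl-6-[(4R)-2-sulfanylidene-1,3-dioxolan-4-yl]-1,2-dioxan-3-yl]propanoate | COC(=O)[C@H](C)[C@@H]1CC[C@@](C)([C@H]2COC(=S)O2)OO1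
F5 | step 18 | methyl (2R)-2-[(3S,6R)-6-[(3E)-6-hydroxy-4-methylhex-3-en-1-yl]-6-methyl-1,2-dioxan-3-yl]propanoate | COC(=O)[C@H](C)[C@@H]1CC[C@@](C)(CC/C=C(\C)CCO)OO1
F6 | step 18 | methyl (2R)-2-[(3S,6R)-6-[(3E)-6-iodo-4-methylhex-3-en-1-yl]-6-methyl-1,2-dioxan-3-yl]propanoate | COC(=O)[C@H](C)[C@@H]1CC[C@@](C)(CC/C=C(\C)CCI)OO1
F7 | step 18 | bromo[(1E)-2,6-dimethylhepta-1,5-dien-1-yl]zinc | Br[Zn]/C=C(\C)CCC=C(C)C
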